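## Retrosynthetic overview

1. The acetate goes on last. Ring B (the acetylcyclohexene) is opened at its C=C bond by a retro-aldol condensation. This gives a cyclopentane with a CH2CHO arm (masked as a terminal alkyne) on the quaternary carbon and a 3-oxobutyl arm (masked as a dioxolane) trans to it.
2. The tertiary carbinol is cut next to its CH2 group. This gives a cyclopentyl methyl ketone and a six-carbon γ-oxido alkyllithium whose carbinol center comes from a CBS reduction.
3. Key step: the cis-acetylcyclopentane comes from a 2-diazocyclohexanone by a Wolff 1,2-shift (six- to five-membered ring). The ketene is captured by methyllithium and the enolate is protonated kinetically.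
4. The cyclohexanone comes from 3-bromocyclohexenone by Sonogashira coupling, copper-catalysed asymmetric conjugate methylation (quaternary carbon) and an anti-selective Mukaiyama–Michael addition to butenone.
5. Ring order: a purchased six-membered ring is contracted to ring A (five-membered), then ring B (six-membered) is closed last.

Assumption: the configuration is taken exactly as written in the SMILES (side chain 3S,6S; core 1S,3aR,7aS), and the five small building blocks are taken as commercial.

## Route

Step 1
Reactants: 1 3-bromocyclohex-2-en-1-one; 2 ethynyltrimethylsilane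
Product: 3 3-[(trimethylsilyl)ethynyl]cyclohex-2-en-1-one
Conditions: PdCl2(PPh3)2 (2 mol %), CuI (4 mol %), Et3N (2 equiv), THF, rt
Reagents that add atoms: none
Why: Sonogashira coupling in which the β-bromo enone is an activated vinyl halide for oxidative addition to zerovalent palladium and the silyl cap blocks a second coupling; no stereocenter is formed.

Step 2
Reactants: 3 3-[(trimethylsilyl)ethynyl]cyclohex-2-en-1-one
Product: 5 (S)-trimethyl({3-methyl-3-[(trimethylsilyl)ethynyl]cyclohex-1-en-1-yl}oxy)silane, via magnesium enolate 4 (not isolated)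
Conditions: MeMgBr (1.2 equiv), Cu(OTf)2 (3 mol %), tert-leucinol-derived hydroxyalkyl N-mesityl imidazolinium hexafluorophosphate (NHC precursor, 4 mol %, enantiomer chosen for the S product), Et2O, −10 °C; then Me3SiCl (2 equiv), Et3N, DMPU, −10 °C to rt
Reagents that add atoms: methylmagnesium bromide C[Mg]Br; chlorotrimethylsilane C[Si](C)(C)Cl
Why: Copper-catalysed asymmetric conjugate addition of a Grignard reagent to a cyclic enynone, in which the bidentate alkoxy-NHC copper catalyst directs methyl transfer 1,4 rather than 1,6 and to one enantioface, which sets the quaternary carbon as S, while silylation fixes the enolate regiochemistry.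

Step 3
Reactants: 5 (S)-trimethyl({3-methyl-3-[(trimethylsilyl)ethynyl]cyclohex-1-en-1-yl}oxy)silane; 6 but-3-en-2-one
Product: 8 (2R,3S)-3-methyl-2-(3-oxobutyl)-3-[(trimethylsilyl)ethynyl]cyclohexan-1-one, via silyl enol ether 7 (not isolated)
Conditions: HNTf2 (2 mol %), CH2Cl2, −78 °C; then aq citric acid, 0 °C
Reagents that add atoms: none
Why: Mukaiyama–Michael addition under silylium catalysis, in which the slim alkynyl group sits pseudoaxial on the half-chair enol ether so that butenone is attacked along the chair-like axial trajectory anti to it, placing the new chain trans to the alkyne and cis to the methyl group (2R) under kinetic control.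

Step 4
Reactants: 8 (2R,3S)-3-methyl-2-(3-oxobutyl)-3-[(trimethylsilyl)ethynyl]cyclohexan-1-one
Product: 9 (2R,3S)-3-methyl-2-[2-(2-methyl-1,3-dioxolan-2-yl)ethyl]-3-[(trimethylsilyl)ethynyl]cyclohexan-1-one
Conditions: Me3SiOCH2CH2OSiMe3 (1.2 equiv), Me3SiOTf (5 mol %), CH2Cl2, −78 to −40 °C; pyridine quench
Reagents that add atoms: 1,2-bis(trimethylsilyloxy)ethane C[Si](C)(C)OCCO[Si](C)(C)C
Why: Noyori ketalisation, in which the open methyl ketone reacts at low temperature while the ring ketone next to a tertiary and a quaternary carbon does not, and the aprotic non-basic medium leaves the epimerisable C2 untouched.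

Step 5
Reactants: 9 (2R,3S)-3-methyl-2-[2-(2-methyl-1,3-dioxolan-2-yl)ethyl]-3-[(trimethylsilyl)ethynyl]cyclohexan-1-one
Product: 11 (2R,3S)-6-diazo-3-methyl-2-[2-(2-methyl-1,3-dioxolan-2-yl)ethyl]-3-[(trimethylsilyl)ethynyl]cyclohexan-1-one, via trifluoroacetyl ketone 10 (not isolated)
Conditions: LiN(SiMe3)2 (1.1 equiv), THF, −78 °C; CF3CO2CH2CF3 (1.2 equiv); buffered aqueous work-up; then MeSO2N3 (1.5 equiv), Et3N (1.5 equiv), H2O (1 equiv), MeCN, rt
Reagents that add atoms: methanesulfonyl azide CS(=O)(=O)N=[N+]=[N-]
Why: Detrifluoroacetylative Regitz-type diazo transfer, in which the amide base removes the only accessible kinetic proton (C6 methylene), the trifluoroacetyl group activates that carbon for diazo transfer and is then lost, and no stereocenter is touched.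

Step 6
Reactants: 11 (2R,3S)-6-diazo-3-methyl-2-[2-(2-methyl-1,3-dioxolan-2-yl)ethyl]-3-[(trimethylsilyl)ethynyl]cyclohexan-1-one
Product: 14 1-{(1S,2S,3S)-3-methyl-2-[2-(2-methyl-1,3-dioxolan-2-yl)ethyl]-3-[(trimethylsilyl)ethynyl]cyclopentyl}ethan-1-one, via ketene 12 (not isolated), via lithium enolate 13 (not isolated)
Conditions: hν (365 nm LED), dry THF, −78 °C, until N2 evolution stops; MeLi (1.05 equiv), −78 °C; AcOH (1.2 equiv in THF), −78 °C
Reagents that add atoms: methyllithium [Li]C
Why: Proposed new method: irradiation expels N2 from the s-cis-locked cyclic diazo ketone and C2 migrates with retention from the carbonyl carbon to the carbene carbon (Wolff 1,2-shift, six- to five-membered ring) to give a dialkylketene that persists at −78 °C without protic traps; MeLi attacks its sp carbon in-plane from the open side and gives the tetrasubstituted lithium enolate regiospecifically, and protonation from the face opposite the adjacent side chain and the 1,3-related methyl group sets C1 as the contra-thermodynamic cis-acetyl epimer (1S); the closest known reaction types are the photochemical Wolff ring contraction with alcohol or amine capture and the addition of organolithiums to isolated ketenes followed by kinetic enolate protonation.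

Step 7
Reactants: 15 3-chloropropanoyl chloride; 16 isopropenylmagnesium bromide
Product: 17 5-chloro-2-methylpent-1-en-3-one
Conditions: CuI (5 mol %), THF, −78 °C, slow addition of 16 (1.0 equiv); used crude
Reagents that add atoms: none
Why: Copper-catalysed acylation of a Grignard reagent by an acid chloride, in which at −78 °C and with slow addition the acyl chloride outcompetes the product ketone and the β-chloride is retained; no stereocenter is formed.

Step 8
Reactants: 17 5-chloro-2-methylpent-1-en-3-one
Product: 18 (S)-5-chloro-2-methylpent-1-en-3-ol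
Conditions: (R)-Me-CBS oxazaborolidine (10 mol %), catecholborane (1.5 equiv), toluene, −78 °C; aqueous work-up
Reagents that add atoms: none
Why: Corey–Bakshi–Shibata reduction, in which the isopropenyl group acts as the large and the chloroethyl group as the small substituent on the oxazaborolidine–borane complex so that hydride reaches one face and gives the S alcohol, while catecholborane at low temperature spares the alkene.

Step 9
Reactants: 18 (S)-5-chloro-2-methylpent-1-en-3-ol; 14 1-{(1S,2S,3S)-3-methyl-2-[2-(2-methyl-1,3-dioxolan-2-yl)ethyl]-3-[(trimethylsilyl)ethynyl]cyclopentyl}ethan-1-one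
Product: 21 (3S,6S)-6-{(1S,2S,3S)-3-ethynyl-3-methyl-2-[2-(2-methyl-1,3-dioxolan-2-yl)ethyl]cyclopentyl}-2-methylhept-1-ene-3,6-diol, via dilithio reagent 19 (not isolated), via dilithium dialkoxide 20 (not isolated)
Conditions: 18, n-BuLi (1.0 equiv), THF, −78 °C; lithium 4,4'-di-tert-butylbiphenylide (2.0 equiv), −78 °C; 14 (0.8 equiv), −78 °C; then MeOH, K2CO3 (20 mol %), rt
Reagents that add atoms: none
Why: Reductive lithiation of the alkoxide-masked chloride gives a γ-oxido alkyllithium that adds 1,2 to the methyl ketone under Felkin–Anh control (ring carbon C2 anti to the nucleophile, hydrogen flanking its path), which sets the tertiary carbinol as S, and methanolysis then removes the alkynyl silyl group.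

Step 10
Reactants: 21 (3S,6S)-6-{(1S,2S,3S)-3-ethynyl-3-methyl-2-[2-(2-methyl-1,3-dioxolan-2-yl)ethyl]cyclopentyl}-2-methylhept-1-ene-3,6-diol
Product: 22 2-{(1R,2S,3S)-3-[(2S,5S)-2,5-dihydroxy-6-methylhept-6-en-2-yl]-1-methyl-2-[2-(2-methyl-1,3-dioxolan-2-yl)ethyl]cyclopentyl}acetaldehyde
Conditions: [CpRu(MeCN)3]PF6 (5 mol %), 5,5'-bis(trifluoromethyl)-2,2'-bipyridine (5 mol %), NMP–H2O 4:1, 40 °C
Reagents that add atoms: water O
Why: Ruthenium-catalysed anti-Markovnikov alkyne hydration through a vinylidene complex, which only the terminal alkyne can form, so that oxygen ends on the terminal carbon as the aldehyde and the 1,1-disubstituted alkene, the ketal and the alcohols are untouched.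

Step 11
Reactants: 22 2-{(1R,2S,3S)-3-[(2S,5S)-2,5-dihydroxy-6-methylhept-6-en-2-yl]-1-methyl-2-[2-(2-methyl-1,3-dioxolan-2-yl)ethyl]cyclopentyl}acetaldehyde
Product: 24 1-{(1S,3aR,7aS)-1-[(2S,5S)-2,5-dihydroxy-6-methylhept-6-en-2-yl]-3a-methyl-2,3,3a,4,7,7a-hexahydro-1H-inden-6-yl}ethan-1-one, via keto aldehyde 23 (not isolated)
Conditions: HCl (1 M aq, 0.2 equiv), THF, rt; then KOH (0.5 equiv), MeOH, 0 °C to rt
Reagents that add atoms: water O
Why: Ketal hydrolysis followed by intramolecular aldol condensation, in which the internal α-methylene of the methyl ketone closes a six-membered ring on the aldehyde (the alternatives are an eight-membered ring or attack of a neopentyl aldehyde enolate on a ketone) and E1cB loss of water gives the acetylcyclohexene, the trans ring fusion being fixed by the two existing stereocenters.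

Step 12
Reactants: 24 1-{(1S,3aR,7aS)-1-[(2S,5S)-2,5-dihydroxy-6-methylhept-6-en-2-yl]-3a-methyl-2,3,3a,4,7,7a-hexahydro-1H-inden-6-yl}ethan-1-one
Product: 25 (3S,6S)-6-[(1S,3aR,7aS)-6-acetyl-3a-methyl-2,3,3a,4,7,7a-hexahydro-1H-inden-1-yl]-6-hydroxy-2-methylhept-1-en-3-yl acetate
Conditions: Ac2O (1.2 equiv), pyridine (3 equiv), DMAP (5 mol %), CH2Cl2, 0 °C
Reagents that add atoms: acetic anhydride CC(=O)OC(C)=O
Why: DMAP-catalysed chemoselective acylation, in which the secondary allylic alcohol reacts far faster than the hindered tertiary alcohol and the configuration is kept because the C–O bond is not broken.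

## Compound list

1 | 3-bromocyclohex-2-en-1-one | O=C1C=C(Br)CCC1 | starting material
2 | ethynyltrimethylsilane | C#C[Si](C)(C)C | starting material
3 | 3-[(trimethylsilyl)ethynyl]cyclohex-2-en-1-one | O=C1C=C(C#C[Si](C)(C)C)CCC1 | intermediate
4 | bromomagnesium (S)-3-methyl-3-[(trimethylsilyl)ethynyl]cyclohex-1-en-1-olate | Br[Mg]OC1=C[C@@](C)(C#C[Si](C)(C)C)CCC1 | intermediate
5 | (S)-trimethyl({3-methyl-3-[(trimethylsilyl)ethynyl]cyclohex-1-en-1-yl}oxy)silane | C[Si](C)(C)OC1=C[C@@](C)(C#C[Si](C)(C)C)CCC1 | intermediate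
6 | but-3-en-2-one | C=CC(C)=O | starting material
7 | (2R,3S)-3-methyl-2-[(2Z)-3-(trimethylsilyloxy)but-2-en-1-yl]-3-[(trimethylsilyl)ethynyl]cyclohexan-1-one | O=C1CCC[C@](C)(C#C[Si](C)(C)C)[C@H]1C/C=C(\O[Si](C)(C)C)C | intermediate
8 | (2R,3S)-3-methyl-2-(3-oxobutyl)-3-[(trimethylsilyl)ethynyl]cyclohexan-1-one | O=C1CCC[C@](C)(C#C[Si](C)(C)C)[C@H]1CCC(C)=O | intermediate
9 | (2R,3S)-3-methyl-2-[2-(2-methyl-1,3-dioxolan-2-yl)ethyl]-3-[(trimethylsilyl)ethynyl]cyclohexan-1-one | O=C1CCC[C@](C)(C#C[Si](C)(C)C)[C@H]1CCC2(C)OCCO2 | intermediate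
10 | (2R,3S)-3-methyl-2-[2-(2-methyl-1,3-dioxolan-2-yl)ethyl]-6-(trifluoroacetyl)-3-[(trimethylsilyl)ethynyl]cyclohexan-1-one (enolised, C6 not defined) | O=C1C(C(=O)C(F)(F)F)CC[C@](C)(C#C[Si](C)(C)C)[C@H]1CCC2(C)OCCO2 | intermediate
11 | (2R,3S)-6-diazo-3-methyl-2-[2-(2-methyl-1,3-dioxolan-2-yl)ethyl]-3-[(trimethylsilyl)ethynyl]cyclohexan-1-one | O=C1C(=[N+]=[N-])CC[C@](C)(C#C[Si](C)(C)C)[C@H]1CCC2(C)OCCO2 | intermediate
12 | ring-contracted cyclopentylidene ketene (ring substituents configured as in 14) | O=C=C1CC[C@](C)(C#C[Si](C)(C)C)[C@H]1CCC2(C)OCCO2 | intermediate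
13 | lithium (Z)-enolate of 14 (exocyclic, oxygen on the side of the substituted ring carbon) | [Li]O/C(C)=C1/CC[C@](C)(C#C[Si](C)(C)C)[C@H]1CCC2(C)OCCO2 | intermediate
14 | 1-{(1S,2S,3S)-3-methyl-2-[2-(2-methyl-1,3-dioxolan-2-yl)ethyl]-3-[(trimethylsilyl)ethynyl]cyclopentyl}ethan-1-one | CC(=O)[C@H]1CC[C@](C)(C#C[Si](C)(C)C)[C@H]1CCC2(C)OCCO2 | intermediate
15 | 3-chloropropanoyl chloride | O=C(Cl)CCCl | starting material
16 | isopropenylmagnesium bromide | C=C(C)[Mg]Br | starting material
17 | 5-chloro-2-methylpent-1-en-3-one | C=C(C)C(=O)CCCl | intermediate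
18 | (S)-5-chloro-2-methylpent-1-en-3-ol | C=C(C)[C@H](CCCl)O | intermediate
19 | lithium (3S)-5-lithio-2-methylpent-1-en-3-olate | C=C(C)[C@H](CC[Li])O[Li] | intermediate
20 | dilithium dialkoxide of the C-silylated form of 21 | C=C(C)[C@H](CC[C@](C)(O[Li])[C@H]1CC[C@](C)(C#C[Si](C)(C)C)[C@H]1CCC2(C)OCCO2)O[Li] | intermediate
21 | (3S,6S)-6-{(1S,2S,3S)-3-ethynyl-3-methyl-2-[2-(2-methyl-1,3-dioxolan-2-yl)ethyl]cyclopentyl}-2-methylhept-1-ene-3,6-diol | C=C(C)[C@H](CC[C@](C)(O)[C@H]1CC[C@](C)(C#C)[C@H]1CCC2(C)OCCO2)O | intermediate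
22 | 2-{(1R,2S,3S)-3-[(2S,5S)-2,5-dihydroxy-6-methylhept-6-en-2-yl]-1-methyl-2-[2-(2-methyl-1,3-dioxolan-2-yl)ethyl]cyclopentyl}acetaldehyde | C=C(C)[C@H](CC[C@](C)(O)[C@H]1CC[C@](C)(CC=O)[C@H]1CCC2(C)OCCO2)O | intermediate
23 | 2-{(1R,2S,3S)-3-[(2S,5S)-2,5-dihydroxy-6-methylhept-6-en-2-yl]-1-methyl-2-(3-oxobutyl)cyclopentyl}acetaldehyde | C=C(C)[C@H](CC[C@](C)(O)[C@H]1CC[C@](C)(CC=O)[C@H]1CCC(C)=O)O | intermediate
24 | 1-{(1S,3aR,7aS)-1-[(2S,5S)-2,5-dihydroxy-6-methylhept-6-en-2-yl]-3a-methyl-2,3,3a,4,7,7a-hexahydro-1H-inden-6-yl}ethan-1-one | C=C(C)[C@H](CC[C@](C)(O)[C@H]1CC[C@]2(C)CC=C(C(C)=O)C[C@@H]12)O | intermediate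
25 | (3S,6S)-6-[(1S,3aR,7aS)-6-acetyl-3a-methyl-2,3,3a,4,7,7a-hexahydro-1H-inden-1-yl]-6-hydroxy-2-methylhept-1-en-3-yl acetate | C=C(C)[C@H](CC[C@](C)(O)[C@H]1CC[C@]2(C)CC=C(C(C)=O)C[C@@H]12)OC(C)=O | target

## Step count and risks

Total steps: 12. Longest linear sequence: 10 (steps 1 to 6 and 9 to 12).

The three steps most likely to fail are steps 3, 6 and 9.

**Step 3.** The enol ether carbon is hindered because it sits next to the quaternary center, and the 2R center it forms is the kinetic, less stable epimer. If the conjugate addition is sluggish or the configuration erodes, the bond is made by SN2 alkylation instead.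
- The fallback sets out from 5.
- MeLi (1.0 equiv, THF, 0 °C) cleaves the O–Si bond and gives lithium enolate F1.
- F1 is alkylated with 2-(2-iodoethyl)-2-methyl-1,3-dioxolane in THF–DMPU at −40 °C, again anti to the pseudoaxial alkyne.
- This delivers the ketal ketone directly, so the route is rejoined at 9 and step 4 is skipped.

**Step 6 (the proposed new step).** The ketene may dimerise or be lost before capture. MeLi may attack unreacted diazo ketone. The protonation may also be less face-selective than expected. The fallback uses the classical Wolff ring contraction with amine capture.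
- It sets out from 11.
- Irradiation at 365 nm in THF at 0 °C in the presence of N,O-dimethylhydroxylamine (3 equiv) gives Weinreb amide F2. C1 is set by tautomerisation of the amide enol from the same open face.
- MeMgBr (1.5 equiv, THF, 0 °C) then converts F2 into the methyl ketone, and the route is rejoined at 14.

**Step 9.** The methyl ketone is hindered and enolisable, and the Felkin–Anh preference on a cyclopentyl ketone may be weak or even inverted. If the addition gives mainly the epimer at the carbinol carbon, the two carbon groups are brought in the other order.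
- The fallback sets out from 11, which is converted as above into Weinreb amide F2.
- F2 is acylated by the dilithio reagent 19 (THF, −78 °C) to give hydroxy ketone F3.
- MeLi (3 equiv, Et2O, −78 °C) adds to F3 and gives the dilithium dialkoxide, so the route is rejoined at 20.
- The same carbonyl face stays open to attack, so exchanging nucleophile and resident group inverts the outcome at the carbinol carbon.

Further compounds
F1 | step 3 | lithium (S)-3-methyl-3-[(trimethylsilyl)ethynyl]cyclohex-1-en-1-olate | [Li]OC1=C[C@@](C)(C#C[Si](C)(C)C)CCC1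
F2 | step 6 | (1S,2S,3S)-N-methoxy-N,3-dimethyl-2-[2-(2-methyl-1,3-dioxolan-2-yl)ethyl]-3-[(trimethylsilyl)ethynyl]cyclopentane-1-carboxamide | CON(C)C(=O)[C@H]1CC[C@](C)(C#C[Si](C)(C)C)[C@H]1CCC2(C)OCCO2
F3 | step 9 | (4S)-4-hydroxy-5-methyl-1-{(1S,2S,3S)-3-methyl-2-[2-(2-methyl-1,3-dioxolan-2-yl)ethyl]-3-[(trimethylsilyl)ethynyl]cyclopentyl}hex-5-en-1-one | C=C(C)[C@H](CCC(=O)[C@H]1CC[C@](C)(C#C[Si](C)(C)C)[C@H]1CCC2(C)OCCO2)O
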